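The plan cuts two bonds of the benzene ring, C1–C6 and C2–C3 (C1 carries the CH2CH2O-acyl chain, C4 the hydroxyl). The para C1/C4 relationship is that of a 4-substituted cyclohex-2-enone. The phenol oxygen therefore travels as a ketone, and the only hydroxyl ever acylated is aliphatic. In one operation, an enamine Michael addition to methyl vinyl ketone and an aldol condensation join an acyclic aldehyde to a four-carbon enone and close the carbocycle. The precursor is the linear 4-oxobutyl ester of dotriacontanoic acid, whose aldehyde α-carbon already holds the complete acyloxyethyl arm. Aerobic palladium-catalysed dehydrogenation then aromatises the ring.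

Key step: step 3

Assumption: every C32 compound is a wax that dissolves poorly in cold or strongly polar media, so each step is specified in a warm, weakly polar solvent or co-solvent; ring atoms are numbered as in the arene (C1 side chain, C4 oxygen); the amine catalyst is taken as the racemate, so every compound with an sp3 C1 is a racemate.

Step 1
Reactants: 1 dotriacontanoic acid; 2 butane-1,4-diol
Product: 4 4-hydroxybutyl dotriacontanoate, via dotriacontanoyl chloride 3 (not isolated)
Conditions: (COCl)2 (1.5 equiv), DMF (cat.), toluene, 50 °C; evaporate; residue in warm THF added slowly to 2 (10 equiv), pyridine (2 equiv), DMAP (cat.), THF, 40 °C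
Reagents that add atoms: none
Why: DMF-catalysed acid chloride formation followed by pyridine/DMAP-assisted O-acylation (nucleophilic acyl substitution) is routine for fatty acids, and the tenfold excess of the symmetrical, water-extractable diol makes a second acylation statistically minor.

Step 2
Reactants: 4 4-hydroxybutyl dotriacontanoate
Product: 5 4-oxobutyl dotriacontanoate
Conditions: TEMPO (10 mol%), PhI(OAc)2 (1.2 equiv), CH2Cl2, 35–40 °C
Reagents that add atoms: none
Why: The oxoammonium-mediated TEMPO/PhI(OAc)2 oxidation of a primary alcohol stops at the aldehyde when water is absent, is mild enough to leave the ester alone, and tolerates the gentle warming needed to keep the wax dissolved.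

Step 3
Reactants: 5 4-oxobutyl dotriacontanoate; 6 methyl vinyl ketone
Product: 9 racemic 2-(4-oxocyclohex-2-en-1-yl)ethyl dotriacontanoate, via keto aldehyde 7 (not isolated), via ring aldol 8 (not isolated)
Conditions: rac-2-[diphenyl(trimethylsilyloxy)methyl]pyrrolidine (10 mol%), ethyl 3,4-dihydroxybenzoate (20 mol%), 6 (3 equiv), toluene, 40 °C; strip excess 6; TsOH·H2O (30 mol%), toluene, reflux, water separator
Reagents that add atoms: none
Why: The secondary amine condenses with the CHO of 5 to an E-enamine whose nucleophilic carbon (future ring C1, already carrying the acyloxyethyl arm) adds to the CH2 terminus of 6 (future C6), while the catechol ester hydrogen-bonds to the enone and helps hydrolyse the product iminium ion, releasing 7 and the catalyst. After surplus 6 is removed, TsOH enolises the methyl ketone toward its CH3 group (future C3), the enol attacks the protonated aldehyde carbon (future C2) to give aldol 8, and azeotropic removal of water drives dehydration to the conjugated enone 9. The closest known reaction type is the organocatalytic Robinson annulation of α-unbranched aldehydes with methyl vinyl ketone (enamine Michael addition, then acid-mediated intramolecular aldol condensation), a standard entry to 4-alkylcyclohex-2-enones. The single ring closes in the favoured 6-(enolendo)-exo-trig mode, and this is the only realistic closure, because attack by the internal ketone CH2 on the aldehyde, or by the aldehyde α-carbon on the ketone, would give four-membered rings. C1 becomes a stereocentre in the Michael event and forms as a racemate under the racemic catalyst, the carbinol centre of 8 vanishes on dehydration, and C1 itself is flattened in step 4, so no control element is needed. The step needs cross-Michael addition to beat aldehyde self-aldolisation, a single alkylation, and survival of the ester: the bulky diphenyl(silyloxy)methyl group and the excess of 6 secure the first, the reluctance of α-branched 7 to form an enamine secures the second, and the hydroxide- and alkoxide-free medium, with the ester oxygen three bonds from the enamine carbon and out of reach of β-elimination, secures the third.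

Step 4
Reactants: 9 racemic 2-(4-oxocyclohex-2-en-1-yl)ethyl dotriacontanoate
Product: 11 basalethanolide A [2-(4-hydroxyphenyl)ethyl dotriacontanoate], via cyclohexa-2,5-dienone 10 (not isolated)
Conditions: Pd(O2CCF3)2 (5 mol%), 2-(dimethylamino)pyridine (10 mol%), TsOH·H2O (20 mol%), O2 (1 atm), DMSO–PhCl 1:1, 80 °C
Reagents that add atoms: none
Why: In this aerobic palladium-catalysed dehydrogenation of a cyclohexenone, divalent palladium forms the enolate at the C5 methylene, β-hydride elimination from C6 gives dienone 10, whose C1–H allows irreversible tautomerisation to the phenol, O2 returns zerovalent palladium to the divalent state, and the ester sees neither base nor nucleophile while the C4 oxygen can only end para to C1.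

Compound list
1 | dotriacontanoic acid | CCCCCCCCCCCCCCCCCCCCCCCCCCCCCCCC(=O)O | starting material
2 | butane-1,4-diol | OCCCCO | starting material
3 | dotriacontanoyl chloride | CCCCCCCCCCCCCCCCCCCCCCCCCCCCCCCC(=O)Cl | intermediate
4 | 4-hydroxybutyl dotriacontanoate | CCCCCCCCCCCCCCCCCCCCCCCCCCCCCCCC(=O)OCCCCO | intermediate
5 | 4-oxobutyl dotriacontanoate | CCCCCCCCCCCCCCCCCCCCCCCCCCCCCCCC(=O)OCCCC=O | intermediate
6 | methyl vinyl ketone (but-3-en-2-one) | CC(=O)C=C | starting material
7 | 3-formyl-6-oxoheptyl dotriacontanoate (racemic) | CCCCCCCCCCCCCCCCCCCCCCCCCCCCCCCC(=O)OCCC(C=O)CCC(C)=O | intermediate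
8 | 2-(2-hydroxy-4-oxocyclohexyl)ethyl dotriacontanoate (racemic, both diastereomers) | CCCCCCCCCCCCCCCCCCCCCCCCCCCCCCCC(=O)OCCC1CCC(=O)CC1O | intermediate
9 | 2-(4-oxocyclohex-2-en-1-yl)ethyl dotriacontanoate (racemic) | CCCCCCCCCCCCCCCCCCCCCCCCCCCCCCCC(=O)OCCC1C=CC(=O)CC1 | intermediate
10 | 2-(4-oxocyclohexa-2,5-dien-1-yl)ethyl dotriacontanoate (achiral) | CCCCCCCCCCCCCCCCCCCCCCCCCCCCCCCC(=O)OCCC1C=CC(=O)C=C1 | intermediate
11 | basalethanolide A, 2-(4-hydroxyphenyl)ethyl dotriacontanoate (no stereocentre) | CCCCCCCCCCCCCCCCCCCCCCCCCCCCCCCC(=O)OCCc1ccc(O)cc1 | target

Total step count: 4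
Longest linear sequence: 4 steps (1 → 4 → 5 → 9 → 11)

Steps most likely to fail

Step 3. The unbranched aldehyde may self-condense through its own enamine. The vinyl ketone may polymerise. Turnover may be slow because the waxy substrate forces dilute, warm toluene. The fallback sets out from 5 and replaces catalysis by a preformed, stoichiometric enamine. Compound 5 is condensed with piperidine (1.1 equiv, 4 Å molecular sieves, toluene, 25–40 °C) and the volatiles are stripped to leave (E)-4-(piperidin-1-yl)but-3-en-1-yl dotriacontanoate F1. No free aldehyde then remains as an aldol partner. Treatment with 6 in toluene (25 to 80 °C, Stork enamine reaction) should give the formal [4+2] adduct 2-[6-methyl-2-(piperidin-1-yl)-3,4-dihydro-2H-pyran-3-yl]ethyl dotriacontanoate F2. Buffered hydrolysis (AcOH, NaOAc, H2O–THF, 60 °C) opens F2 to 7. There the fallback rejoins the route ahead of the TsOH closure to 9.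

Step 4. The lipophilic substrate may partition poorly into the DMSO phase. The catalyst may then aggregate to metallic palladium before conversion is complete, and the dehydrogenation would stall. The fallback sets out from 9 and fixes the enol first. Soft enolisation (TBSOTf, Et3N, CH2Cl2, 25 °C; the ketone reacts far faster than the ester) should give the 2-silyloxy-1,3-diene 2-[4-(tert-butyldimethylsilyloxy)cyclohexa-2,4-dien-1-yl]ethyl dotriacontanoate F3. This is oxidised with stoichiometric Pd(OAc)2 in THF–MeCN at 40 °C (Saegusa–Ito oxidation). The sequence comes back to the route at dienone 10, which tautomerises to 11.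

Step 1. The polar diol may separate from the lipophilic acyl chloride. That raises the local proportion of acyl donor and favours double acylation, and the valuable acid is lost. The fallback sets out from 3 and removes the statistical element. Commercial 4-(benzyloxy)butan-1-ol (1.05 equiv) is acylated with 3 (pyridine, DMAP, toluene, 40 °C) to give 4-(benzyloxy)butyl dotriacontanoate F4. Neutral hydrogenolysis (H2, Pd/C, THF–EtOAc, 40 °C) then frees the alcohol and returns to the route at 4.

Further compounds
F1 | step 3 | (E)-4-(piperidin-1-yl)but-3-en-1-yl dotriacontanoate | CCCCCCCCCCCCCCCCCCCCCCCCCCCCCCCC(=O)OCC/C=C/N1CCCCC1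
F2 | step 3 | 2-[6-methyl-2-(piperidin-1-yl)-3,4-dihydro-2H-pyran-3-yl]ethyl dotriacontanoate (racemic, both diastereomers) | CCCCCCCCCCCCCCCCCCCCCCCCCCCCCCCC(=O)OCCC1CC=C(C)OC1N2CCCCC2
F3 | step 4 | 2-[4-(tert-butyldimethylsilyloxy)cyclohexa-2,4-dien-1-yl]ethyl dotriacontanoate (racemic) | CCCCCCCCCCCCCCCCCCCCCCCCCCCCCCCC(=O)OCCC1C=CC(O[Si](C)(C)C(C)(C)C)=CC1
F4 | step 1 | 4-(benzyloxy)butyl dotriacontanoate | CCCCCCCCCCCCCCCCCCCCCCCCCCCCCCCC(=O)OCCCCOCc1ccccc1
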